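No rate constant lay on the table at the meeting. The readings offered a share instead.

| flask | substrate | target | time |
|---|---|---|---|
| south-east | 300 mM |  |  |
| west | 120 mM |  |  |
| south | 300 mM | 90.0 mM |  |
| south-west | 600 mM |  |  |
| east | 1500 mM |  | 46 h |

- south-east run (time / h: [target] / mM): 6.6: 41.9; 13: 71.4; 20: 100.0; 26: 114.2; 33: 129.3; 39: 134.5; 46: 140.6
- west run (time / h: [target] / mM): 6.6: 16.7; 13: 29.6; 20: 40.4; 26: 47.3; 33: 52.0; 39: 54.5; 46: 55.4
- south run (time / h: [target] / mM): 6.6: 123.2; 13: 148.1; 20: 168.7; 26: 177.3; 33: 184.1; 39: 188.8; 46: 187.9
- south-west run (time / h: [target] / mM): 6.6: 83.5; 13: 145.2; 20: 196.2; 26: 225.8; 33: 253.7; 39: 269.6; 46: 279.1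

(scatter of a reading: 0.9 mM)

* how the opening rate goes with [substrate] round the charge of the south-east run: the exponent of the rate at two percent of substrate gone to target (one fixed amount of target, the same in the runs compared)
* target in the east run at 46 h, as a share of the substrate charged

- Overall: substrate -> target.
- Constant volume, constant temperature.
- An order is taken over about fifteen percent of the charge, up and down.

Minutes. The first speaker worked from the south-west run. She read 46.5 % as the closing share, the fraction of the charge standing as target at 46 h. The west run gave 46.2 % and the south-east run 46.9 %. One west reading scatters by 0.750 % of its charge. So she held that the closing share shows no trend with charge across these runs.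

The second speaker took the first readings, at 6.6 h. From the south-east to the south-west run the charge doubles, and target rises by a ratio of 1.99. That gave him an exponent of 0.995. He warned that this compares equal times, not equal target, and spans more than the range the order is taken over.

The third speaker objected that the east charge is 2.50 times the south-west charge, with no reading there. She also noted that the south run, charged with target, closes at 48.2 % of substrate and target together.

My own reckoning stayed with 0.995 and, for the east run, 46.5 %. The forecast said “the kinetics are effectively first order in overall concentration”. It gave an order of 0.98 (0.88 to 1.08). For the east run it gave 46 % (43.5 % to 47.3 %), lower than my share.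

The flask gave an order of 1.0 and, for the east run, 46.6 %.

    2 substrate ⇌ intermediate + substrate (0.1332 M⁻¹ h⁻¹, 0.4968 M⁻¹ h⁻¹)
    intermediate → target (0.01912 h⁻¹)
    substrate → target (0.02462 h⁻¹)
    target → decomposed product (0.01339 h⁻¹)

The step from substrate to target carries the target of the east run: its constant, 0.0246 h⁻¹, has no concentration in it, so this step runs in proportion to the substrate present. With that step taken away, the east run reaches 12.1 % at 46 h instead of 46.6 %, about a quarter of the closing share read in the south-west run.

The earlier runs and the new flask were generated by integration with constants of no real substance; scatter was added.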